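## The problem

Compound 32 is a germacranolide: a ten-membered carbocycle (C1–C10) with an α,β-unsaturated γ-lactone fused at C6/C7 (lactone oxygen on C6, C12 carbonyl, C7=C11 double bond, acetoxymethyl C13 on C11), a methacrylate on the C8 oxygen, and two trisubstituted cis-oxiranes at C1–C10 and C4–C5. A ten-membered ring resists direct closure, and because both oxiranes have their ring carbons cis, the synthesis must pass through a cyclodecadiene with two Z trisubstituted olefins of secure geometry. Six stereocentres (1R,4S,5R,6R,8R,10S) have to be set; drawn on the flattened ring, O6, O8 and both oxirane oxygens lie on the same face. Only C8 can be bought, so C4/C5 must be tied to it through a rigid intermediate; C6 can then be taken from C5 (hydride addition to an α,β-epoxy ketone is predictably erythro), and C1/C10 from the free C8 hydroxyl. The sensitive functions are the methacrylate (Michael acceptor), the allylic C13 acetate, the acidic γ-hydrogen of the butenolide at C6, the pairing of a 4,5-epoxide with a 1(10) olefin (transannular cyclisation under acid) and, before C6 is reduced, a β-silyloxy ketone that eliminates with base. The feature that opens the problem is that C6 and C10 are 1,5-related across C7–C8–C9: a temporary C6–C10 bond turns the macrocycle into a cis-fused bicyclo[5.3.0]decane (cyclopentane C6–C7–C8–C9–C10, cycloheptene C10–C1–C2–C3–C4=C5–C6). In that bicycle the C4=C5 olefin is necessarily cis, a tertiary C6 hydroxyl is in place to direct its epoxidation, and a leaving group on C1 makes the ring-fusion bond cleavable to the C6 ketone and the Z C1=C10 olefin.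

## Retrosynthesis

**C8 ester.** The C8–O acyl bond of 32 is cut first, giving alcohol 31. The methacrylate would not survive enolates, hydrides, fluoride or palladium, so it must be the last group to go on. The forward step is a plain acylation of a secondary alcohol.

**1,10-Epoxide.** The two C–O bonds of the C1–C10 oxirane are cut, leading to homoallylic alcohol 30 and, one step back, to its silyl ether 29. Epoxidising after esterification would leave no directing group, whereas in 30 the free C8 hydroxyl can deliver the oxygen. The forward reaction must put the oxirane cis to O8 and leave the electron-poor butenolide alkene alone.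

**C11–C13 bond.** In 29 the acetoxymethyl group is removed as an sp2–sp3 coupling, through alcohol 28 and vinyl triflate 27, back to the enol 26 of an α-keto lactone. The neighbouring options were weaker. Dehydrating an 11-hydroxy lactone can eliminate toward C13 as well as C7 and depends on the C11 configuration. Condensing a pyruvate at the ketone stage leaves the geometry of a tetrasubstituted alkene uncontrolled. In 26 the double bond can only be C7=C11, because the keto form enolises in one direction. The forward steps required are an enol triflation and a Stille hydroxymethylation.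

**Lactone annulation.** Enol 26 is traced to hydroxy lactone 24 (oxidation level), then to keto ester 22 (O6–C12 lactone bond and C6–H bond), then to ketone 19 and ethyl glyoxylate 20 (C7–C11 aldol bond). Ketone 19 is what the ring-forming step delivers: carbonyl on C6, only C7 enolisable, and an oxirane on C5 to steer the hydride. The forward sequence needs a kinetic enolate that keeps its β-silyloxy group and an erythro-selective reduction.

**Key disconnection.** The C6–C10 bond is re-formed in 19: the C6 carbonyl becomes a tertiary alcohol and the C1=C10 olefin becomes a C1 mesylate, which is hydroazulenol 17. Against macrolactonisation-type closures or metathesis (poor control of a Z trisubstituted olefin in a ten-membered ring), this trades the medium ring for a five- and a seven-membered ring. Olefin geometry becomes a question of relative configuration. The forward step needs the mesylate anti-periplanar to the ring-fusion bond.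

**4,5-Epoxide.** The oxirane of 17 is removed to give allylic alcohol 16, and the sulfonate to give diol 15. Epoxidising here rather than on the macrocycle is the main reinforcement of the plan. Once the lactone is closed there is no free hydroxyl on C6, and peripheral attack on medium-ring allylic systems is expected to give the other C4/C5 diastereomer. In the bicycle the tertiary C6 hydroxyl and the convex face point the same way. The price is that the C8-to-C10 relation, otherwise irrelevant, must be controlled.

**C5–C6 bond.** Diol 15 is opened at C5–C6 to iodo ketone 13, with a vinyllithium adding to the cyclopentanone. The Z vinyl iodide carries the future C4=C5 geometry, and the tether enforces cis ring fusion.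

**C1–C10 bond.** Aldol 13 is cut into enone 3 and aldehyde 11. Conjugate reduction generates the tetrasubstituted enolate regiospecifically. The aldol must set C10 (anti to the silyloxy group) and the C1/C10 relation that later decides olefin geometry.

**Building blocks.** Enone 3 comes from commercial silyloxy enone 1 through iodide 2. Aldehyde 11 comes from ester 10, made from bromide 7 and tert-butyl acetate 8; 7 derives from iodo alcohol 6 and propargyl alcohol 4.

## Roads not taken

**Alternative 1:** The cut is at the oxirane C–O bond on C5 and the lactone O6–C12 bond. Seco ester A1 (free tertiary hydroxyl on C4, trans 5,6-epoxide, E methyl ester at C12) would be treated with DBU. The C4 alkoxide opens the epoxide at C5 (Payne rearrangement) and the released C6 alkoxide lactonises to A2, which is the same compound as 29.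
- Merits: C5 is set by inversion and C6 by retention in one stereospecific event, so no hydride has to find the right face of C6; an irreversible ring closure pulls the Payne equilibrium over.
- Weak points: A1 already contains the ten-membered ring and the Z olefin, which this step does not provide. It also needs a tetrasubstituted C7=C11 alkene with the ester cis to C6 and a trans epoxide, both made selectively on a flexible ring. Under DBU the C4 alkoxide can also reach C12, and the allylic acetate is exposed.
- Comparison: in the handling of C6 this road is better than the chosen one, whose step 13 depends on facial selectivity. The chosen plan offers in return ring formation and olefin geometry from one stereospecific fragmentation, and C4/C5 fixed in a rigid bicycle.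

**Alternative 2:** The cut is the C5–C6 bond. Aldehyde A3 (formyl group on the methoxymethyl-protected quaternary C4, γ-unsubstituted butenolide) would be converted with tBuMe2SiOTf and triethylamine into its 2-silyloxyfuran. MgBr2·OEt2 would then make the furan γ-carbon add to the tethered aldehyde, closing the ring to carbinol A4 (vinylogous Mukaiyama aldol).
- Merits: convergent; the butenolide with its acetate is finished on a small fragment, clearly easier than steps 12–17 here; C5 and C6 form together.
- Weak points: a ten-membered ring is closed by C–C bond formation onto a neopentyl aldehyde (strain, dilution). Simple and facial selectivity must both be right with C8 as a remote control element. The C4 ether/C5 carbinol pair must still become the oxirane, which needs acid to remove the acetal and a displacement with inversion at C5.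
- Comparison: better in convergence and in lactone construction. The chosen plan offers a ring made without entropic penalty, guaranteed Z geometry and an oxirane made directly.

**Alternative 3:** The cut is C7–C11. Keto acrylate A5 (acrylate on O6, ketone on C7) would be treated with DABCO or PMe3. The ester enolate adds to the ketone (intramolecular Baylis–Hillman reaction) to give α-methylene-β-hydroxy lactone A6, whose tertiary allylic oxygen is then transposed as the acetate to C13.
- Merits: three operations deliver the whole butenolide including the acetate, shorter than steps 12–17 here; the C7 configuration is irrelevant.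
- Weak points: it needs oxygen on C6 and the ketone on C7, whereas the ring-forming fragmentation places the ketone on C6, so a carbonyl transposition or another ring synthesis is required. Baylis–Hillman additions to ketones are slow and the acrylate of a β-ketol can be lost by elimination. Both olefins remain to be epoxidised when no hydroxyl on C6 is left to direct the 4,5-epoxidation.
- Comparison: better in step economy of the lactone. The chosen plan offers an annulation that starts from the carbonyl position the key step provides and an oxirane configured before the ring is opened.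

Key step: step 11

Remark: germacrane numbering (C1–C15) is used for every ten-membered compound and for the matching carbons of the bicyclic precursors; TBSO stands for tert-butyldimethylsilyloxy; compounds 22 to 25 are carried as mixtures of epimers at C7 and C11, centres that become trigonal in step 14.

## Steps

Step 1
Reactants: 1 (S)-4-TBSO-cyclopent-2-en-1-one
Product: 2 (S)-4-TBSO-2-iodocyclopent-2-en-1-one
Conditions: I2, pyridine, CH2Cl2, 0 °C to rt
Reagents that add atoms: iodine, II
Why: α-Iodination of an enone by conjugate addition of pyridine, iodination of the enolate and loss of pyridine (Baylis–Hillman-type addition–elimination); the silyloxy-bearing centre is not involved.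

Step 2
Reactants: 2 (S)-4-TBSO-2-iodocyclopent-2-en-1-one
Product: 3 (S)-4-TBSO-2-methylcyclopent-2-en-1-one
Conditions: Me4Sn, Pd2(dba)3 (cat.), AsPh3, CuI, NMP, 50 °C
Reagents that add atoms: tetramethylstannane, C[Sn](C)(C)C
Why: Stille coupling of an α-iodoenone under neutral conditions, chosen because the 4-silyloxy enone eliminates under the basic conditions of other couplings.

Step 3
Reactants: 4 prop-2-yn-1-ol
Product: 6 (Z)-3-iodo-2-methylprop-2-en-1-ol, via alkenylmagnesium alkoxide 5 (not isolated)
Conditions: MeMgBr (2.2 equiv), CuI (10 mol%), THF, −10 °C to rt; then I2, −10 °C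
Reagents that add atoms: methylmagnesium bromide, C[Mg]Br; iodine, II
Why: Copper-catalysed anti carbomagnesiation of the propargylic alkoxide places methyl on C2 and magnesium on C3 cis to the CH2O group; iodinolysis with retention gives the Z iodide that will become the C4=C5 olefin.

Step 4
Reactants: 6 (Z)-3-iodo-2-methylprop-2-en-1-ol
Product: 7 (Z)-3-bromo-1-iodo-2-methylprop-1-ene
Conditions: CBr4, PPh3, CH2Cl2, 0 °C
Reagents that add atoms: carbon tetrabromide, BrC(Br)(Br)Br
Why: Appel reaction of a primary allylic alcohol; the vinyl iodide and its geometry are untouched.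

Step 5
Reactants: 7 (Z)-3-bromo-1-iodo-2-methylprop-1-ene; 8 tert-butyl acetate
Product: 10 tert-butyl (Z)-5-iodo-4-methylpent-4-enoate, via lithium enolate 9 (not isolated)
Conditions: LiN(iPr)2, THF, −78 °C; then 7, −78 to −20 °C
Reagents that add atoms: none
Why: SN2 alkylation of an ester enolate by a primary allylic bromide; the vinyl iodide is inert to the enolate at this temperature.

Step 6
Reactants: 10 tert-butyl (Z)-5-iodo-4-methylpent-4-enoate
Product: 11 (Z)-5-iodo-4-methylpent-4-enal
Conditions: iBu2AlH (1.05 equiv), CH2Cl2, −78 °C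
Reagents that add atoms: none
Why: Partial reduction of an ester to the aldehyde through the aluminium hemiacetal, which is stable at −78 °C and collapses on work-up.

Step 7
Reactants: 3 (S)-4-TBSO-2-methylcyclopent-2-en-1-one; 11 (Z)-5-iodo-4-methylpent-4-enal
Product: 13 (2S,4R)-4-TBSO-2-[(1S,4Z)-1-hydroxy-5-iodo-4-methylpent-4-en-1-yl]-2-methylcyclopentan-1-one, via lithium enolate 12 (not isolated)
Conditions: LiBH(sec-Bu)3, THF, −78 °C; then 11, −78 °C; AcOH, −78 °C
Reagents that add atoms: none
Why: Conjugate hydride addition to the β-unsubstituted enone gives the tetrasubstituted enolate regiospecifically (reductive aldol); the aldehyde should add to the face anti to the C8 silyloxy group, setting C10, and through a closed Zimmerman–Traxler transition state of this ring enolate, placing the C1 hydroxyl syn to the C10 methyl.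

Step 8
Reactants: 13 (2S,4R)-4-TBSO-2-[(1S,4Z)-1-hydroxy-5-iodo-4-methylpent-4-en-1-yl]-2-methylcyclopentan-1-one
Product: 15 (2R,3aS,8S,8aS)-2-TBSO-5,8a-dimethyl-1,2,3,3a,6,7,8,8a-octahydroazulene-3a,8-diol, via dilithio intermediate 14 (not isolated)
Conditions: tBuLi (3.2 equiv), THF, −78 °C; then aq. NH4Cl
Reagents that add atoms: none
Why: After deprotonation of the hydroxyl, iodine–lithium exchange gives a configurationally stable Z vinyllithium that adds to the neighbouring ketone (7-exo-trig anionic cyclisation); the tether on C10 can reach only its own face of the carbonyl, so the ring fusion is cis and C6 is set.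

Step 9
Reactants: 15 (2R,3aS,8S,8aS)-2-TBSO-5,8a-dimethyl-1,2,3,3a,6,7,8,8a-octahydroazulene-3a,8-diol
Product: 16 (2R,3aS,8S,8aS)-2-TBSO-3a-hydroxy-5,8a-dimethyl-1,2,3,3a,6,7,8,8a-octahydroazulen-8-yl methanesulfonate
Conditions: MsCl, pyridine, CH2Cl2, 0 °C
Reagents that add atoms: methanesulfonyl chloride, CS(=O)(=O)Cl
Why: Sulfonylation of the secondary C1 hydroxyl; the tertiary allylic C6 hydroxyl does not react under these non-sulfene conditions.

Step 10
Reactants: 16 (2R,3aS,8S,8aS)-2-TBSO-3a-hydroxy-5,8a-dimethyl-1,2,3,3a,6,7,8,8a-octahydroazulen-8-yl methanesulfonate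
Product: 17 (2R,3aR,4R,5S,8S,8aS)-2-TBSO-4,5-epoxy-3a-hydroxy-5,8a-dimethyldecahydroazulen-8-yl methanesulfonate
Conditions: VO(acac)2 (cat.), tBuOOH, CH2Cl2, 0 °C to rt
Reagents that add atoms: tert-butyl hydroperoxide, CC(C)(C)OO
Why: Hydroxyl-directed epoxidation of a cyclic tertiary allylic alcohol: the vanadate ester delivers oxygen to the olefin face syn to the C6 hydroxyl, which is also the convex face of the cis-fused bicycle, and this fixes C4 and C5 as in 32. Mesylation comes first so that no C1 hydroxyl is left to open the new oxirane across the ring.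

Step 11
Reactants: 17 (2R,3aR,4R,5S,8S,8aS)-2-TBSO-4,5-epoxy-3a-hydroxy-5,8a-dimethyldecahydroazulen-8-yl methanesulfonate
Product: 19 (1S,4R,6Z,10S)-4-TBSO-6,10-dimethyl-11-oxabicyclo[8.1.0]undec-6-en-2-one, via potassium alkoxide 18 (not isolated)
Conditions: KOtBu (1.0 equiv), THF, −40 to 0 °C
Reagents that add atoms: none
Why: Potassium tert-butoxide deprotonates the tertiary C6 hydroxyl; in alkoxide 18 an oxygen lone pair, the C6–C10 bond and the C1–O bond of the mesylate are anti-periplanar, so formation of the C6 carbonyl, scission of the ring-fusion bond and departure of mesylate occur in one concerted step (Grob fragmentation; the closest known reaction type is the Wharton fragmentation of bicyclic 1,3-diol monosulfonates to cyclodecenones). The ten-membered ring is not closed but uncovered by cutting the bond shared by the five- and seven-membered rings, so no ring-closure mode applies and no dilution is needed. No stereocentre is created: C1, C6 and C10 become trigonal, and C4, C5 and C8 are spectators. The selectivity needed is olefin geometry, and it is stereospecific: with the mesylate equatorial on the seven-membered ring (anti to C6–C10) and C2 anti to the C10 methyl, C9 and C2 end up cis, which is the Z C1=C10 olefin; this relative configuration was fixed in step 7. The cis epoxy alkoxide cannot undergo Payne rearrangement, because O6 and the oxirane oxygen are on the same face and backside attack at C5 is impossible. One equivalent of base at low temperature is used because 19 is a β-silyloxy ketone that would lose the silyloxy group by β-elimination with excess base.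

Step 12
Reactants: 19 (1S,4R,6Z,10S)-4-TBSO-6,10-dimethyl-11-oxabicyclo[8.1.0]undec-6-en-2-one; 20 ethyl glyoxylate
Product: 22 ethyl (1(10)Z,4S,5S,8R)-8-TBSO-4,5-epoxy-11-hydroxy-6-oxo-13-norgermacr-1(10)-en-12-oate as C7/C11 epimers, via lithium enolate 21 (not isolated)
Conditions: LiN(iPr)2, THF, −78 °C; then 20, −78 °C; AcOH, −78 °C
Reagents that add atoms: none
Why: Only C7 can be deprotonated (C5 is an oxirane carbon), so the kinetic enolate forms on the required side and adds to the aldehyde (aldol reaction); at −78 °C the β-silyloxy group is retained.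

Step 13
Reactants: 22 ethyl (1(10)Z,4S,5S,8R)-8-TBSO-4,5-epoxy-11-hydroxy-6-oxo-13-norgermacr-1(10)-en-12-oate
Product: 24 (1(10)Z,4S,5R,6R,8R)-8-TBSO-4,5-epoxy-11-hydroxy-13-norgermacr-1(10)-en-6,12-olide as C7/C11 epimers, via hydroxy ester 23 (not isolated)
Conditions: Zn(BH4)2, Et2O, −20 °C; then DBU (cat.), CH2Cl2, rt
Reagents that add atoms: none
Why: Chelation-controlled reduction of an α,β-epoxy ketone: zinc bridges the carbonyl and oxirane oxygens and hydride adds to the face away from C4, giving the erythro epoxy alcohol, which is (6R). The C6 hydroxyl then closes onto the ethyl ester (5-exo-trig lactonisation) with retention at C6.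

Step 14
Reactants: 24 (1(10)Z,4S,5R,6R,8R)-8-TBSO-4,5-epoxy-11-hydroxy-13-norgermacr-1(10)-en-6,12-olide
Product: 26 (1(10)Z,4S,5R,6R,8R)-8-TBSO-4,5-epoxy-11-hydroxy-13-norgermacra-1(10),7(11)-dien-6,12-olide, via keto lactone 25 (not isolated)
Conditions: Dess–Martin periodinane, NaHCO3, CH2Cl2, 0 °C to rt
Reagents that add atoms: none
Why: Dess–Martin oxidation of the secondary α-hydroxy lactone gives the α-keto lactone, which exists as its enol; enolisation can only go toward C7, so the C7=C11 double bond is placed without ambiguity and both uncontrolled centres disappear.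

Step 15
Reactants: 26 (1(10)Z,4S,5R,6R,8R)-8-TBSO-4,5-epoxy-11-hydroxy-13-norgermacra-1(10),7(11)-dien-6,12-olide
Product: 27 (1(10)Z,4S,5R,6R,8R)-8-TBSO-4,5-epoxy-11-(trifluoromethanesulfonyloxy)-13-norgermacra-1(10),7(11)-dien-6,12-olide
Conditions: PhNTf2, Et3N, CH2Cl2, 0 °C
Reagents that add atoms: N-phenylbis(trifluoromethanesulfonimide), O=S(=O)(N(c1ccccc1)S(=O)(=O)C(F)(F)F)C(F)(F)F
Why: O-Sulfonylation of the acidic enol with a mild triflating agent gives the vinyl triflate; the weak amine base spares the butenolide γ-hydrogen.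

Step 16
Reactants: 27 (1(10)Z,4S,5R,6R,8R)-8-TBSO-4,5-epoxy-11-(trifluoromethanesulfonyloxy)-13-norgermacra-1(10),7(11)-dien-6,12-olide
Product: 28 (1(10)Z,4S,5R,6R,8R)-8-TBSO-4,5-epoxy-13-hydroxygermacra-1(10),7(11)-dien-6,12-olide
Conditions: Bu3SnCH2OH, Pd(PPh3)4 (cat.), LiCl, dioxane, 80 °C
Reagents that add atoms: (tributylstannyl)methanol, CCCC[Sn](CCCC)(CCCC)CO
Why: Stille coupling of a vinyl triflate with a hydroxymethylstannane puts C13 on C11 with the double bond position and the lactone untouched.

Step 17
Reactants: 28 (1(10)Z,4S,5R,6R,8R)-8-TBSO-4,5-epoxy-13-hydroxygermacra-1(10),7(11)-dien-6,12-olide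
Product: 29 (1(10)Z,4S,5R,6R,8R)-13-acetoxy-8-TBSO-4,5-epoxygermacra-1(10),7(11)-dien-6,12-olide
Conditions: Ac2O, pyridine, DMAP (cat.), CH2Cl2, 0 °C
Reagents that add atoms: acetic anhydride, CC(=O)OC(C)=O
Why: Acylation of the primary allylic alcohol; no other hydroxyl is free.

Step 18
Reactants: 29 (1(10)Z,4S,5R,6R,8R)-13-acetoxy-8-TBSO-4,5-epoxygermacra-1(10),7(11)-dien-6,12-olide
Product: 30 (1(10)Z,4S,5R,6R,8R)-13-acetoxy-4,5-epoxy-8-hydroxygermacra-1(10),7(11)-dien-6,12-olide
Conditions: Bu4NF, AcOH (1:1), THF, 0 °C to rt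
Reagents that add atoms: none
Why: Fluoride cleavage of the silyl ether; buffering with acetic acid keeps the medium near neutral, which protects the acetate, the butenolide γ-hydrogen and the epoxide.

Step 19
Reactants: 30 (1(10)Z,4S,5R,6R,8R)-13-acetoxy-4,5-epoxy-8-hydroxygermacra-1(10),7(11)-dien-6,12-olide
Product: 31 (1R,4S,5R,6R,8R,10S)-13-acetoxy-1,10:4,5-diepoxy-8-hydroxygermacr-7(11)-en-6,12-olide
Conditions: VO(acac)2 (cat.), tBuOOH, CH2Cl2, 0 °C
Reagents that add atoms: tert-butyl hydroperoxide, CC(C)(C)OO
Why: Homoallylic hydroxyl-directed epoxidation: in the chair-like vanadate transition state with C7 equatorial and C1 in the outside position, oxygen should be delivered to the C1=C10 face that gives the (1R,10S) oxirane, cis to O8 on the flattened ring. The tetrasubstituted butenolide alkene is electron-poor and should not react.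

Step 20
Reactants: 31 (1R,4S,5R,6R,8R,10S)-13-acetoxy-1,10:4,5-diepoxy-8-hydroxygermacr-7(11)-en-6,12-olide
Product: 32 (1R,4S,5R,6R,8R,10S)-13-acetoxy-1,10:4,5-diepoxy-8-(2-methylprop-2-enoyloxy)germacr-7(11)-en-6,12-olide
Conditions: methacrylic anhydride, Et3N, DMAP (cat.), CH2Cl2, 0 °C to rt
Reagents that add atoms: methacrylic anhydride, C=C(C)C(=O)OC(=O)C(C)=C
Why: DMAP-catalysed acylation of the secondary alcohol with retention at C8; it is placed last because the methacrylate is a Michael acceptor.

## Compound list

1 | (S)-4-(tert-butyldimethylsilyloxy)cyclopent-2-en-1-one | O=C1C=C[C@@H](O[Si](C)(C)C(C)(C)C)C1 | starting material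
2 | (S)-4-(tert-butyldimethylsilyloxy)-2-iodocyclopent-2-en-1-one | O=C1C(I)=C[C@@H](O[Si](C)(C)C(C)(C)C)C1 | intermediate
3 | (S)-4-(tert-butyldimethylsilyloxy)-2-methylcyclopent-2-en-1-one | O=C1C(C)=C[C@@H](O[Si](C)(C)C(C)(C)C)C1 | intermediate
4 | prop-2-yn-1-ol (propargyl alcohol) | C#CCO | starting material
5 | bromomagnesium (Z)-3-(bromomagnesio)-2-methylprop-2-en-1-olate | C/C(CO[Mg]Br)=C/[Mg]Br | intermediate (not isolated)
6 | (Z)-3-iodo-2-methylprop-2-en-1-ol | OC/C(C)=C\I | intermediate
7 | (Z)-3-bromo-1-iodo-2-methylprop-1-ene | BrC/C(C)=C\I | intermediate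
8 | tert-butyl acetate | CC(=O)OC(C)(C)C | starting material
9 | lithium enolate of tert-butyl acetate | [Li]OC(=C)OC(C)(C)C | intermediate (not isolated)
10 | tert-butyl (Z)-5-iodo-4-methylpent-4-enoate | CC(C)(C)OC(=O)CC/C(C)=C\I | intermediate
11 | (Z)-5-iodo-4-methylpent-4-enal | O=CCC/C(C)=C\I | intermediate
12 | lithium (R)-4-(tert-butyldimethylsilyloxy)-2-methylcyclopent-1-en-1-olate | [Li]OC1=C(C)C[C@@H](O[Si](C)(C)C(C)(C)C)C1 | intermediate (not isolated)
13 | (2S,4R)-4-(tert-butyldimethylsilyloxy)-2-[(1S,4Z)-1-hydroxy-5-iodo-4-methylpent-4-en-1-yl]-2-methylcyclopentan-1-one | C[C@]1(C[C@@H](O[Si](C)(C)C(C)(C)C)CC1=O)[C@@H](O)CC/C(C)=C\I | intermediate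
14 | dilithio derivative of 13 (lithium alkoxide at C1, Z vinyllithium at C5) | C[C@]1(C[C@@H](O[Si](C)(C)C(C)(C)C)CC1=O)[C@@H](O[Li])CC/C(C)=C\[Li] | intermediate (not isolated)
15 | (2R,3aS,8S,8aS)-2-(tert-butyldimethylsilyloxy)-5,8a-dimethyl-1,2,3,3a,6,7,8,8a-octahydroazulene-3a,8-diol (cis-fused; 3a-OH, 8a-CH3 and 2-OTBS on one face, 8-OH on the other) | C[C@@]12C[C@@H](O[Si](C)(C)C(C)(C)C)C[C@]1(O)C=C(C)CC[C@@H]2O | intermediate
16 | (2R,3aS,8S,8aS)-2-(tert-butyldimethylsilyloxy)-3a-hydroxy-5,8a-dimethyl-1,2,3,3a,6,7,8,8a-octahydroazulen-8-yl methanesulfonate | C[C@@]12C[C@@H](O[Si](C)(C)C(C)(C)C)C[C@]1(O)C=C(C)CC[C@@H]2OS(C)(=O)=O | intermediate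
17 | (2R,3aR,4R,5S,8S,8aS)-2-(tert-butyldimethylsilyloxy)-4,5-epoxy-3a-hydroxy-5,8a-dimethyldecahydroazulen-8-yl methanesulfonate (oxirane cis to the 3a-OH) | C[C@@]12C[C@@H](O[Si](C)(C)C(C)(C)C)C[C@]1(O)[C@H]1O[C@@]1(C)CC[C@@H]2OS(C)(=O)=O | intermediate (key-step precursor)
18 | potassium 3a-alkoxide of 17 | C[C@@]12C[C@@H](O[Si](C)(C)C(C)(C)C)C[C@]1(O[K])[C@H]1O[C@@]1(C)CC[C@@H]2OS(C)(=O)=O | intermediate (not isolated)
19 | (1S,4R,6Z,10S)-4-(tert-butyldimethylsilyloxy)-6,10-dimethyl-11-oxabicyclo[8.1.0]undec-6-en-2-one; in germacrane numbering the (1(10)Z,4S,5S,8R)-4,5-epoxy-8-silyloxy-6-ketone lacking C11–C13 | CC(C)(C)[Si](C)(C)O[C@@H]1C/C(C)=C\CC[C@]2(C)O[C@@H]2C(=O)C1 | intermediate (key-step product)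
20 | ethyl glyoxylate | O=CC(=O)OCC | starting material
21 | lithium 6,7-enolate of 19 | CC(C)(C)[Si](C)(C)O[C@@H]1C/C(C)=C\CC[C@]2(C)O[C@@H]2C(O[Li])=C1 | intermediate (not isolated)
22 | ethyl (1(10)Z,4S,5S,8R)-8-(tert-butyldimethylsilyloxy)-4,5-epoxy-11-hydroxy-6-oxo-13-norgermacr-1(10)-en-12-oate, epimers at C7 and C11 | CC(C)(C)[Si](C)(C)O[C@@H]1C/C(C)=C\CC[C@]2(C)O[C@@H]2C(=O)C1C(O)C(=O)OCC | intermediate
23 | ethyl (1(10)Z,4S,5R,6R,8R)-8-(tert-butyldimethylsilyloxy)-4,5-epoxy-6,11-dihydroxy-13-norgermacr-1(10)-en-12-oate, epimers at C7 and C11 | CC(C)(C)[Si](C)(C)O[C@@H]1C/C(C)=C\CC[C@]2(C)O[C@@H]2[C@H](O)C1C(O)C(=O)OCC | intermediate (not isolated)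
24 | (1(10)Z,4S,5R,6R,8R)-8-(tert-butyldimethylsilyloxy)-4,5-epoxy-11-hydroxy-13-norgermacr-1(10)-en-6,12-olide, epimers at C7 and C11 | CC(C)(C)[Si](C)(C)O[C@@H]1C/C(C)=C\CC[C@]2(C)O[C@@H]2[C@@H]2OC(=O)C(O)C21 | intermediate
25 | (1(10)Z,4S,5R,6R,8R)-8-(tert-butyldimethylsilyloxy)-4,5-epoxy-11-oxo-13-norgermacr-1(10)-en-6,12-olide, epimers at C7 | CC(C)(C)[Si](C)(C)O[C@@H]1C/C(C)=C\CC[C@]2(C)O[C@@H]2[C@@H]2OC(=O)C(=O)C21 | intermediate (not isolated)
26 | (1(10)Z,4S,5R,6R,8R)-8-(tert-butyldimethylsilyloxy)-4,5-epoxy-11-hydroxy-13-norgermacra-1(10),7(11)-dien-6,12-olide (enol of 25) | CC(C)(C)[Si](C)(C)O[C@@H]1C/C(C)=C\CC[C@]2(C)O[C@@H]2[C@@H]2OC(=O)C(O)=C21 | intermediate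
27 | (1(10)Z,4S,5R,6R,8R)-8-(tert-butyldimethylsilyloxy)-4,5-epoxy-11-(trifluoromethanesulfonyloxy)-13-norgermacra-1(10),7(11)-dien-6,12-olide | CC(C)(C)[Si](C)(C)O[C@@H]1C/C(C)=C\CC[C@]2(C)O[C@@H]2[C@@H]2OC(=O)C(OS(=O)(=O)C(F)(F)F)=C21 | intermediate
28 | (1(10)Z,4S,5R,6R,8R)-8-(tert-butyldimethylsilyloxy)-4,5-epoxy-13-hydroxygermacra-1(10),7(11)-dien-6,12-olide | CC(C)(C)[Si](C)(C)O[C@@H]1C/C(C)=C\CC[C@]2(C)O[C@@H]2[C@@H]2OC(=O)C(CO)=C21 | intermediate
29 | (1(10)Z,4S,5R,6R,8R)-13-acetoxy-8-(tert-butyldimethylsilyloxy)-4,5-epoxygermacra-1(10),7(11)-dien-6,12-olide | CC(C)(C)[Si](C)(C)O[C@@H]1C/C(C)=C\CC[C@]2(C)O[C@@H]2[C@@H]2OC(=O)C(COC(C)=O)=C21 | intermediate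
30 | (1(10)Z,4S,5R,6R,8R)-13-acetoxy-4,5-epoxy-8-hydroxygermacra-1(10),7(11)-dien-6,12-olide | O[C@@H]1C/C(C)=C\CC[C@]2(C)O[C@@H]2[C@@H]2OC(=O)C(COC(C)=O)=C21 | intermediate
31 | (1R,4S,5R,6R,8R,10S)-13-acetoxy-1,10:4,5-diepoxy-8-hydroxygermacr-7(11)-en-6,12-olide | O[C@@H]1C[C@]2(C)O[C@@H]2CC[C@]2(C)O[C@@H]2[C@@H]2OC(=O)C(COC(C)=O)=C21 | intermediate
32 | (1R,4S,5R,6R,8R,10S)-13-acetoxy-1,10:4,5-diepoxy-8-(2-methylprop-2-enoyloxy)germacr-7(11)-en-6,12-olide (CNP0212980.1) | C=C(C)C(=O)O[C@@H]1C[C@]2(C)O[C@@H]2CC[C@]2(C)O[C@@H]2[C@@H]2OC(=O)C(COC(C)=O)=C21 | target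

## Step count and least certain steps

Total: 20 steps. Longest linear sequence: 18 steps (4 to 32, steps 3–20); the enone branch (steps 1 and 2) joins at step 7.

**Step 11 (key step).** The epoxide-bearing seven-membered ring may not hold the mesylate fully anti-periplanar to the C6–C10 bond. Fragmentation would then be slow, and β-elimination of the C8 silyloxy group from the product by the base would compete. In addition, low facial selectivity in step 7 would pass through step 10 as the wrong oxirane configuration. The fallback sets out from 16 and returns at 19; it keeps the same fragmentation but moves the epoxidation behind it. Mesylate 16 is fragmented with KOtBu to the Z,Z-dienone (2Z,6Z,9R)-9-(tert-butyldimethylsilyloxy)-3,7-dimethylcyclodeca-2,6-dien-1-one F1, in which the C8/C10 relation of the precursor no longer matters. Reagent-controlled Corey–Bakshi–Shibata reduction ((S)-oxazaborolidine, BH3·SMe2; the alkenyl side acts as the large group) should give the allylic alcohol (1R,2Z,6Z,9R)-9-(tert-butyldimethylsilyloxy)-3,7-dimethylcyclodeca-2,6-dien-1-ol F2. Hydroxyl-directed epoxidation (VO(acac)2, tBuOOH) should give the cis-epoxy alcohol (1R,2R,4R,6Z,10S)-4-(tert-butyldimethylsilyloxy)-6,10-dimethyl-11-oxabicyclo[8.1.0]undec-6-en-2-ol F3, and Dess–Martin oxidation of F3 gives 19.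

**Step 7.** The aldol of a tetrasubstituted lithium enolate may show poor simple diastereoselection at C1, because an open transition state can compete with the closed one; the C1 epimer would lead to the E olefin in step 11. (Poor facial selectivity relative to C8 is the second risk and is absorbed by the fallback of step 11.) The fallback sets out from 15, obtained together with its C1 epimer after step 8, and returns at 15. The mixture is oxidised (Dess–Martin periodinane) to the single hydroxy ketone (2R,3aS,8aR)-2-(tert-butyldimethylsilyloxy)-3a-hydroxy-5,8a-dimethyl-2,3,3a,6,7,8a-hexahydroazulen-8(1H)-one F4. Evans–Saksena reduction (Me4NBH(OAc)3, AcOH, MeCN) then delivers hydride from the face of the tertiary C6 hydroxyl and should give the anti diol 15 only.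

**Step 13.** Hydride may add with poor facial selectivity at C6, because C7 is a stereogenic centre present as two epimers and the C11 hydroxyl offers zinc a second chelation site that competes with the oxirane. The fallback sets out from 19 and returns at 29; C6 is reduced while C7 is trigonal.
- Enolate 21 is trapped with Eschenmoser's salt to give the Mannich base (1S,4R,6Z,10S)-4-(tert-butyldimethylsilyloxy)-3-[(dimethylamino)methyl]-6,10-dimethyl-11-oxabicyclo[8.1.0]undec-6-en-2-one F5.
- Methylation (MeI) and elimination (NaHCO3) give the methylidene ketone (1S,4R,6Z,10S)-4-(tert-butyldimethylsilyloxy)-6,10-dimethyl-3-methylidene-11-oxabicyclo[8.1.0]undec-6-en-2-one F6.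
- Zn(BH4)2 reduction, now controlled by the oxirane alone, should give the allylic alcohol (1R,2R,4R,6Z,10S)-4-(tert-butyldimethylsilyloxy)-6,10-dimethyl-3-methylidene-11-oxabicyclo[8.1.0]undec-6-en-2-ol F7.
- Esterification with 2-(acetoxymethyl)acrylic acid (dicyclohexylcarbodiimide, DMAP) gives the 2-(acetoxymethyl)acrylate of that alcohol F8.
- Ring-closing metathesis with the second-generation Grubbs catalyst (toluene, 80 °C) closes the butenolide to 29. This closure forms a tetrasubstituted alkene, which is why the route is held in reserve.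

**Step 16.** Transfer of the hydroxymethyl group from tin is slow, so protodestannylation of the reagent and reduction or hydrolysis of the hindered triflate may win. The fallback sets out from 27 and returns at 28. Reductive carbonylation (Pd(OAc)2, 1,3-bis(diphenylphosphino)propane, CO, Et3SiH, Et3N, DMF) gives the aldehyde (1(10)Z,4S,5R,6R,8R)-8-(tert-butyldimethylsilyloxy)-4,5-epoxy-13-oxogermacra-1(10),7(11)-dien-6,12-olide F9. Reduction of the aldehyde alone (NaBH4, CeCl3, MeOH, −78 °C) gives 28.

**Step 19.** Facial selectivity may be poor or reversed, because the delivery model assumes one conformation of the ten-membered ring (C7 equatorial, C1 outside) that the fused butenolide may not allow. The fallback sets out from 29 and returns at 31, replacing substrate direction by reagent control. Shi epoxidation of silyl ether 29 (D-fructose-derived ketone, KHSO5, K2CO3 buffer, MeCN/H2O, 0 °C) should give, by analogy with 1-substituted cycloalkenes, the (1R,10S) diepoxide (1R,4S,5R,6R,8R,10S)-13-acetoxy-8-(tert-butyldimethylsilyloxy)-1,10:4,5-diepoxygermacr-7(11)-en-6,12-olide F10. Desilylation of F10 (Bu4NF, AcOH) gives 31.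

## Further compounds

F1 | step 11 | (2Z,6Z,9R)-9-(tert-butyldimethylsilyloxy)-3,7-dimethylcyclodeca-2,6-dien-1-one | CC(C)(C)[Si](C)(C)O[C@@H]1C/C(C)=C\CC/C(C)=C\C(=O)C1
F2 | step 11 | (1R,2Z,6Z,9R)-9-(tert-butyldimethylsilyloxy)-3,7-dimethylcyclodeca-2,6-dien-1-ol | CC(C)(C)[Si](C)(C)O[C@@H]1C/C(C)=C\CC/C(C)=C\[C@H](O)C1
F3 | step 11 | (1R,2R,4R,6Z,10S)-4-(tert-butyldimethylsilyloxy)-6,10-dimethyl-11-oxabicyclo[8.1.0]undec-6-en-2-ol | CC(C)(C)[Si](C)(C)O[C@@H]1C/C(C)=C\CC[C@]2(C)O[C@@H]2[C@H](O)C1
F4 | step 7 | (2R,3aS,8aR)-2-(tert-butyldimethylsilyloxy)-3a-hydroxy-5,8a-dimethyl-2,3,3a,6,7,8a-hexahydroazulen-8(1H)-one | C[C@@]12C[C@@H](O[Si](C)(C)C(C)(C)C)C[C@]1(O)C=C(C)CCC2=O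
F5 | step 13 | (1S,4R,6Z,10S)-4-(tert-butyldimethylsilyloxy)-3-[(dimethylamino)methyl]-6,10-dimethyl-11-oxabicyclo[8.1.0]undec-6-en-2-one, epimers at C3 | CC(C)(C)[Si](C)(C)O[C@@H]1C/C(C)=C\CC[C@]2(C)O[C@@H]2C(=O)C1CN(C)C
F6 | step 13 | (1S,4R,6Z,10S)-4-(tert-butyldimethylsilyloxy)-6,10-dimethyl-3-methylidene-11-oxabicyclo[8.1.0]undec-6-en-2-one | CC(C)(C)[Si](C)(C)O[C@@H]1C/C(C)=C\CC[C@]2(C)O[C@@H]2C(=O)C1=C
F7 | step 13 | (1R,2R,4R,6Z,10S)-4-(tert-butyldimethylsilyloxy)-6,10-dimethyl-3-methylidene-11-oxabicyclo[8.1.0]undec-6-en-2-ol | CC(C)(C)[Si](C)(C)O[C@@H]1C/C(C)=C\CC[C@]2(C)O[C@@H]2[C@H](O)C1=C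
F8 | step 13 | (1R,2R,4R,6Z,10S)-4-(tert-butyldimethylsilyloxy)-6,10-dimethyl-3-methylidene-11-oxabicyclo[8.1.0]undec-6-en-2-yl 2-(acetoxymethyl)prop-2-enoate | CC(C)(C)[Si](C)(C)O[C@@H]1C/C(C)=C\CC[C@]2(C)O[C@@H]2[C@H](OC(=O)C(=C)COC(C)=O)C1=C
F9 | step 16 | (1(10)Z,4S,5R,6R,8R)-8-(tert-butyldimethylsilyloxy)-4,5-epoxy-13-oxogermacra-1(10),7(11)-dien-6,12-olide | CC(C)(C)[Si](C)(C)O[C@@H]1C/C(C)=C\CC[C@]2(C)O[C@@H]2[C@@H]2OC(=O)C(C=O)=C21
F10 | step 19 | (1R,4S,5R,6R,8R,10S)-13-acetoxy-8-(tert-butyldimethylsilyloxy)-1,10:4,5-diepoxygermacr-7(11)-en-6,12-olide | CC(C)(C)[Si](C)(C)O[C@@H]1C[C@]2(C)O[C@@H]2CC[C@]2(C)O[C@@H]2[C@@H]2OC(=O)C(COC(C)=O)=C21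
A1 | alternative 1 | methyl (1(10)Z,7(11)E)-13-acetoxy-8-(tert-butyldimethylsilyloxy)-5,6-epoxy-4-hydroxygermacra-1(10),7(11)-dien-12-oate with trans 5,6-oxirane (seco ester before the Payne step) | CC(C)(C)[Si](C)(C)O[C@@H]1C/C(C)=C\CC[C@](C)(O)[C@H]2O[C@@H]2/C1=C(/COC(C)=O)C(=O)OC
A2 | alternative 1 | 13-acetoxy-8-(tert-butyldimethylsilyloxy)-4,5-epoxygermacra-1(10),7(11)-dien-6,12-olide (identical with 29) | CC(C)(C)[Si](C)(C)O[C@@H]1C/C(C)=C\CC[C@]2(C)O[C@@H]2[C@@H]2OC(=O)C(COC(C)=O)=C21
A3 | alternative 2 | seco aldehyde: 3-(acetoxymethyl)-4-[(1R,3Z,7S)-1-(tert-butyldimethylsilyloxy)-7-(methoxymethoxy)-3,7-dimethyl-8-oxooct-3-en-1-yl]furan-2(5H)-one | CC(C)(C)[Si](C)(C)O[C@H](C/C(C)=C\CC[C@](C)(OCOC)C=O)C1=C(COC(C)=O)C(=O)OC1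
A4 | alternative 2 | ten-membered C5 carbinol butenolide with C4 methoxymethyl ether and C8 silyl ether | CC(C)(C)[Si](C)(C)O[C@@H]1C/C(C)=C\CC[C@](C)(OCOC)[C@@H](O)[C@@H]2OC(=O)C(COC(C)=O)=C21
A5 | alternative 3 | (1(10)Z,4Z)-8-(tert-butyldimethylsilyloxy)-7-oxo-11,12,13-trinorgermacra-1(10),4-dien-6-yl prop-2-enoate | C=CC(=O)O[C@H]1/C=C(C)\CC/C=C(C)\C[C@@H](O[Si](C)(C)C(C)(C)C)C1=O
A6 | alternative 3 | 8-(tert-butyldimethylsilyloxy)-7-hydroxygermacra-1(10),4,11(13)-trien-6,12-olide (Z,Z; C7 configuration open) | C=C1C(=O)O[C@H]2/C=C(C)\CC/C=C(C)\C[C@@H](O[Si](C)(C)C(C)(C)C)C12O
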